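The flavanone is cut at C2–C3 of ring C. C2 is a methine that is both benzylic to ring B and bonded to O1, so it can be made from the CH2 of an O1 benzyl ether: a rhodium carbenoid at C3 inserts into one of its two C–H bonds. That single operation closes ring C, forms the C2–C3 bond and sets the only stereocentre (2S) under catalyst control. The precursor is an aryl diazomethyl ketone whose ortho oxygen carries a 3,4-bis(silyloxy)benzyl group, with the silylated C7 hydroxyl and the (E)-hydroxyprenyl chain already in place. It is reached from 2,4-dihydroxyacetophenone by Claisen rearrangement, cross-metathesis, Mitsunobu etherification and diazo transfer, without hydroxide or diazomethane.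

Key step: step 11

Abbreviations: TBS = tert-butyldimethylsilyl; TBSO = tert-butyldimethylsilyloxy.

Step 11 is written for the enantiomer of Rh2(PTTL)4 that favours the (2S) product.

Step 1
Reactants: 1 1-(2,4-dihydroxyphenyl)ethanone (2,4-dihydroxyacetophenone); 2 3-bromoprop-1-ene (allyl bromide)
Product: 3 1-[2-hydroxy-4-(prop-2-enyloxy)phenyl]ethanone
Conditions: K2CO3, acetone, reflux
Reagents that add atoms: none
Why: Williamson etherification; the 2-OH is held in a hydrogen bond to the acetyl carbonyl, so only the free, more acidic 4-OH should be alkylated by the allylic bromide.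

Step 2
Reactants: 3 1-[2-hydroxy-4-(prop-2-enyloxy)phenyl]ethanone
Product: 5 1-[2,4-dihydroxy-3-(prop-2-enyl)phenyl]ethanone, via ortho-dienone 4 (not isolated)
Conditions: N,N-diethylaniline, 200 °C, N2
Reagents that add atoms: none
Why: Aromatic Claisen rearrangement ([3,3]-sigmatropic shift) followed by tautomerisation of dienone 4; the chelate between the 2-OH and the acetyl group localises double-bond character in the C3–C4 bond, which should send the allyl group to C3 (between the two oxygens) in preference to C5.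

Step 3
Reactants: 5 1-[2,4-dihydroxy-3-(prop-2-enyl)phenyl]ethanone
Product: 6 1-[4-(TBSO)-2-hydroxy-3-(prop-2-enyl)phenyl]ethanone
Conditions: TBSCl (1.1 equiv), imidazole, CH2Cl2, 0 °C → rt
Reagents that add atoms: tert-butyldimethylsilyl chloride, CC(C)(C)[Si](C)(C)Cl
Why: Imidazole-promoted silyl ether formation; the unchelated 4-OH should react while the hydrogen-bonded, doubly flanked 2-OH is kept free for the later benzylation.

Step 4
Reactants: 6 1-[4-(TBSO)-2-hydroxy-3-(prop-2-enyl)phenyl]ethanone; 7 2-methylprop-2-enal (methacrolein, excess)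
Product: 8 (E)-4-[3-acetyl-6-(TBSO)-2-hydroxyphenyl]-2-methylbut-2-enal
Conditions: second-generation Hoveyda–Grubbs catalyst (5 mol %), 1,4-benzoquinone (10 mol %), CH2Cl2, 40 °C
Reagents that add atoms: none
Why: Olefin cross-metathesis of a terminal alkene with methacrolein, a partner that homodimerises reluctantly and should give the trisubstituted enal as the thermodynamically preferred (E)-isomer; benzoquinone is added to suppress ruthenium hydride migration of the allyl double bond.

Step 5
Reactants: 8 (E)-4-[3-acetyl-6-(TBSO)-2-hydroxyphenyl]-2-methylbut-2-enal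
Product: 9 1-{4-(TBSO)-2-hydroxy-3-[(E)-4-hydroxy-3-methylbut-2-enyl]phenyl}ethanone
Conditions: NaBH4, CeCl3·7H2O, MeOH, −78 °C
Reagents that add atoms: none
Why: Luche 1,2-reduction of the enal in a non-basic medium; the aryl ketone, deactivated by its chelated ortho hydroxyl and the para silyloxy donor, should stay intact at −78 °C, and the alkene geometry is not touched.

Step 6
Reactants: 9 1-{4-(TBSO)-2-hydroxy-3-[(E)-4-hydroxy-3-methylbut-2-enyl]phenyl}ethanone
Product: 10 1-{4-(TBSO)-3-[(E)-4-(TBSO)-3-methylbut-2-enyl]-2-hydroxyphenyl}ethanone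
Conditions: TBSCl (1.2 equiv), imidazole, CH2Cl2, 0 °C → rt
Reagents that add atoms: tert-butyldimethylsilyl chloride, CC(C)(C)[Si](C)(C)Cl
Why: Silyl ether formation at the unhindered primary allylic alcohol, which should be far faster than silylation of the chelated 2-OH.

Step 7
Reactants: 11 3,4-dihydroxybenzaldehyde
Product: 12 3,4-bis(TBSO)benzaldehyde
Conditions: TBSCl (2.3 equiv), imidazole, DMF, rt
Reagents that add atoms: tert-butyldimethylsilyl chloride, CC(C)(C)[Si](C)(C)Cl
Why: Imidazole-promoted silylation of both catechol hydroxyls, which caps ring B with the same fluoride-labile groups used on ring A and leaves the aldehyde untouched.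

Step 8
Reactants: 12 3,4-bis(TBSO)benzaldehyde
Product: 13 [3,4-bis(TBSO)phenyl]methanol
Conditions: NaBH4, EtOH/THF, 0 °C
Reagents that add atoms: none
Why: Borohydride reduction of an aromatic aldehyde to the benzylic alcohol, run cold and briefly so that the aryl silyl ethers should persist.

Step 9
Reactants: 10 1-{4-(TBSO)-3-[(E)-4-(TBSO)-3-methylbut-2-enyl]-2-hydroxyphenyl}ethanone; 13 [3,4-bis(TBSO)phenyl]methanol
Product: 14 1-{2-[3,4-bis(TBSO)benzyloxy]-4-(TBSO)-3-[(E)-4-(TBSO)-3-methylbut-2-enyl]phenyl}ethanone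
Conditions: PPh3, DIAD, THF, 0 °C → rt
Reagents that add atoms: none
Why: Mitsunobu etherification; the phenol of 10, acidified by the ortho acetyl group, protonates the phosphine–azodicarboxylate betaine and its phenoxide displaces the oxyphosphonium derivative of primary benzylic alcohol 13 by SN2, under neutral conditions that should spare the aryl silyl ethers.

Step 10
Reactants: 14 1-{2-[3,4-bis(TBSO)benzyloxy]-4-(TBSO)-3-[(E)-4-(TBSO)-3-methylbut-2-enyl]phenyl}ethanone
Product: 16 2-diazo-1-{2-[3,4-bis(TBSO)benzyloxy]-4-(TBSO)-3-[(E)-4-(TBSO)-3-methylbut-2-enyl]phenyl}ethanone, via trifluoroacetyl diketone 15 (not isolated)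
Conditions: LiN(SiMe3)2, THF, −78 °C; CF3CO2CH2CF3; AcOH quench, extractive work-up; then crude 15, MsN3, Et3N, H2O (1 equiv), MeCN, rt
Reagents that add atoms: methanesulfonyl azide, CS(=O)(=O)N=[N+]=[N-] (supplies both diazo nitrogens); 2,2,2-trifluoroethyl trifluoroacetate, O=C(OCC(F)(F)F)C(F)(F)F (supplies the trifluoroacetyl group of 15, which is lost again on diazo transfer)
Why: Detrifluoroacetylative diazo transfer (a Regitz-type diazo transfer to an activated methyl ketone); the acetyl CH3 is the only enolisable position of 14, its lithium enolate is C-trifluoroacetylated, and the 1,3-dicarbonyl compound 15 should take up the diazo group from the sulfonyl azide with loss of the trifluoroacetyl group, with no hydroxide and no diazomethane involved.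

Step 11
Reactants: 16 2-diazo-1-{2-[3,4-bis(TBSO)benzyloxy]-4-(TBSO)-3-[(E)-4-(TBSO)-3-methylbut-2-enyl]phenyl}ethanone
Product: 17 (2S)-2-[3,4-bis(TBSO)phenyl]-7-(TBSO)-8-[(E)-4-(TBSO)-3-methylbut-2-enyl]-2,3-dihydro-4H-chromen-4-one
Conditions: Rh2(PTTL)4 [dirhodium tetrakis(N-phthaloyl-tert-leucinate)] (1 mol %, the enantiomer that delivers 17), toluene, −40 → 0 °C, slow addition of 16 at high dilution
Reagents that add atoms: none
Why: The dirhodium tetracarboxylate (divalent rhodium) expels N2 from 16 to give an electrophilic acyl carbenoid at C3, which inserts into one benzylic C–H bond of the O1–CH2–aryl group through a concerted, asynchronous three-centre transition state with hydride-transfer character, forming C2–C3 with retention at C2. The closest known reaction type is the chiral dirhodium carboxylate catalysed intramolecular C–H insertion of ortho-alkoxyaryl diazoketones that gives 2-substituted chroman-4-ones. Ring C closes as a six-membered ring by 1,6-insertion (carbenoid carbon as atom 1, C2 as atom 6), the chain C3–C4–C4a–C8a–O1–C2 being held in place by ring A. The C2 stereocentre is set under catalyst control, the phthalimido walls of the tert-leucinate ligands distinguishing the two enantiotopic benzylic hydrogens, and no other stereocentre is present to interfere. The step needs insertion to win over oxonium ylide formation at O1 (which would end in a [1,2]-benzyl shift), carbene dimerisation and alkene cyclopropanation. The substrate helps because the electron-rich bis(silyloxy)phenyl ring makes the C2–H bonds hydridic, O1 is a weakly basic aryl ether oxygen conjugated to the ortho acyl group and crowded by the C8 chain, and the chain alkene sits meta to the carbenoid arm and cannot reach it, while slow addition at high dilution holds back bimolecular paths.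

Step 12
Reactants: 17 (2S)-2-[3,4-bis(TBSO)phenyl]-7-(TBSO)-8-[(E)-4-(TBSO)-3-methylbut-2-enyl]-2,3-dihydro-4H-chromen-4-one
Product: 18 (2S)-2-(3,4-dihydroxyphenyl)-7-hydroxy-8-[(E)-4-hydroxy-3-methylbut-2-enyl]-2,3-dihydro-4H-chromen-4-one (CNP0205253.1)
Conditions: Et3N·3HF (excess), THF/MeCN, rt → 40 °C; pH 7 phosphate buffer work-up
Reagents that add atoms: none
Why: Fluoride-driven desilylation of all four Si–O bonds in a weakly acidic amine–HF medium, where neither a phenoxide nor the C3 enolate forms, so ring C should not open to the chalcone and C2 should keep its configuration; the allylic alcohol and the alkene are inert to the reagent.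

Compound list
1 | 1-(2,4-dihydroxyphenyl)ethanone (2,4-dihydroxyacetophenone) | CC(=O)c1ccc(O)cc1O | starting material
2 | 3-bromoprop-1-ene (allyl bromide) | C=CCBr | starting material
3 | 1-[2-hydroxy-4-(prop-2-enyloxy)phenyl]ethanone | CC(=O)c1ccc(OCC=C)cc1O | intermediate
4 | 4-acetyl-3-hydroxy-2-(prop-2-enyl)cyclohexa-3,5-dien-1-one (racemic ortho-dienone) | CC(=O)C1=C(O)C(CC=C)C(=O)C=C1 | intermediate (not isolated)
5 | 1-[2,4-dihydroxy-3-(prop-2-enyl)phenyl]ethanone | CC(=O)c1ccc(O)c(CC=C)c1O | intermediate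
6 | 1-[4-(tert-butyldimethylsilyloxy)-2-hydroxy-3-(prop-2-enyl)phenyl]ethanone | CC(=O)c1ccc(O[Si](C)(C)C(C)(C)C)c(CC=C)c1O | intermediate
7 | 2-methylprop-2-enal (methacrolein) | CC(=C)C=O | starting material
8 | (E)-4-[3-acetyl-6-(tert-butyldimethylsilyloxy)-2-hydroxyphenyl]-2-methylbut-2-enal | CC(=O)c1ccc(O[Si](C)(C)C(C)(C)C)c(C/C=C(\C)C=O)c1O | intermediate
9 | 1-{4-(tert-butyldimethylsilyloxy)-2-hydroxy-3-[(E)-4-hydroxy-3-methylbut-2-enyl]phenyl}ethanone | CC(=O)c1ccc(O[Si](C)(C)C(C)(C)C)c(C/C=C(\C)CO)c1O | intermediate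
10 | 1-{4-(tert-butyldimethylsilyloxy)-3-[(E)-4-(tert-butyldimethylsilyloxy)-3-methylbut-2-enyl]-2-hydroxyphenyl}ethanone | CC(=O)c1ccc(O[Si](C)(C)C(C)(C)C)c(C/C=C(\C)CO[Si](C)(C)C(C)(C)C)c1O | intermediate
11 | 3,4-dihydroxybenzaldehyde | O=Cc1ccc(O)c(O)c1 | starting material
12 | 3,4-bis(tert-butyldimethylsilyloxy)benzaldehyde | O=Cc1ccc(O[Si](C)(C)C(C)(C)C)c(O[Si](C)(C)C(C)(C)C)c1 | intermediate
13 | [3,4-bis(tert-butyldimethylsilyloxy)phenyl]methanol | OCc1ccc(O[Si](C)(C)C(C)(C)C)c(O[Si](C)(C)C(C)(C)C)c1 | intermediate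
14 | 1-{2-[3,4-bis(tert-butyldimethylsilyloxy)benzyloxy]-4-(tert-butyldimethylsilyloxy)-3-[(E)-4-(tert-butyldimethylsilyloxy)-3-methylbut-2-enyl]phenyl}ethanone | CC(=O)c1ccc(O[Si](C)(C)C(C)(C)C)c(C/C=C(\C)CO[Si](C)(C)C(C)(C)C)c1OCc1ccc(O[Si](C)(C)C(C)(C)C)c(O[Si](C)(C)C(C)(C)C)c1 | intermediate
15 | 1-{2-[3,4-bis(tert-butyldimethylsilyloxy)benzyloxy]-4-(tert-butyldimethylsilyloxy)-3-[(E)-4-(tert-butyldimethylsilyloxy)-3-methylbut-2-enyl]phenyl}-4,4,4-trifluorobutane-1,3-dione | O=C(CC(=O)C(F)(F)F)c1ccc(O[Si](C)(C)C(C)(C)C)c(C/C=C(\C)CO[Si](C)(C)C(C)(C)C)c1OCc1ccc(O[Si](C)(C)C(C)(C)C)c(O[Si](C)(C)C(C)(C)C)c1 | intermediate (not isolated)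
16 | 2-diazo-1-{2-[3,4-bis(tert-butyldimethylsilyloxy)benzyloxy]-4-(tert-butyldimethylsilyloxy)-3-[(E)-4-(tert-butyldimethylsilyloxy)-3-methylbut-2-enyl]phenyl}ethanone | [N-]=[N+]=CC(=O)c1ccc(O[Si](C)(C)C(C)(C)C)c(C/C=C(\C)CO[Si](C)(C)C(C)(C)C)c1OCc1ccc(O[Si](C)(C)C(C)(C)C)c(O[Si](C)(C)C(C)(C)C)c1 | intermediate
17 | (2S)-2-[3,4-bis(tert-butyldimethylsilyloxy)phenyl]-7-(tert-butyldimethylsilyloxy)-8-[(E)-4-(tert-butyldimethylsilyloxy)-3-methylbut-2-enyl]-2,3-dihydro-4H-chromen-4-one | C/C(=C\Cc1c(O[Si](C)(C)C(C)(C)C)ccc2c1O[C@H](c1ccc(O[Si](C)(C)C(C)(C)C)c(O[Si](C)(C)C(C)(C)C)c1)CC2=O)CO[Si](C)(C)C(C)(C)C | intermediate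
18 | (2S)-2-(3,4-dihydroxyphenyl)-7-hydroxy-8-[(E)-4-hydroxy-3-methylbut-2-enyl]-2,3-dihydro-4H-chromen-4-one | C/C(=C\Cc1c(O)ccc2c1O[C@H](c1ccc(O)c(O)c1)CC2=O)CO | target

Total step count: 12. Longest linear sequence: 10 steps (steps 1–6 and 9–12); steps 7 and 8 form the two-step side branch to 13.

Steps most likely to fail

Step 11. The carbenoid may be captured by the lone pair of O1 to give an oxonium ylide that collapses by [1,2]-benzyl shift instead of inserting, or the catalyst may distinguish the two enantiotopic benzylic hydrogens poorly. The fallback drops carbene chemistry and forms the C2–aryl bond by asymmetric 1,4-addition to a chromone; it sets out from 10 and returns to the route at 17.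
- Condensation of 10 with N,N-dimethylformamide dimethyl acetal (toluene, 90 °C) should give (E)-1-{4-(TBSO)-3-[(E)-4-(TBSO)-3-methylbut-2-enyl]-2-hydroxyphenyl}-3-(dimethylamino)prop-2-en-1-one F1.
- Mild acid (AcOH, toluene, 60 °C) should close F1 with loss of dimethylamine to 7-(TBSO)-8-[(E)-4-(TBSO)-3-methylbut-2-enyl]-4H-chromen-4-one F2.
- Separately, commercial 4-bromobenzene-1,2-diol is silylated (TBSCl, imidazole, DMF) to 4-bromo-1,2-bis(TBSO)benzene F3.
- Bromine–lithium exchange (n-BuLi, THF, −78 °C) should give [3,4-bis(TBSO)phenyl]lithium F4, which is trapped with B(OiPr)3 and worked up with aqueous NH4Cl to give [3,4-bis(TBSO)phenyl]boronic acid F5.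
- Base-free rhodium-catalysed asymmetric conjugate addition of F5 to F2 should deliver 17. Conditions: [Rh(OH)(cod)]2 with the antipode of the electron-poor bisphosphine 2,2'-bis[bis(3,4,5-trifluorophenyl)phosphino]-6,6'-dimethoxy-1,1'-biphenyl that leads to (2S), toluene/H2O, rt.

Step 9. The hindered, strongly hydrogen-bonded phenol may be alkylated too slowly, so that the activated benzylic alcohol is consumed by the hydrazide by-product. The fallback replaces redox condensation by a classical SN2 alkylation; it sets out from 13 and 10 and returns at 14.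
- Alcohol 13 is converted with CBr4 and PPh3 (CH2Cl2, 0 °C) into 4-(bromomethyl)-1,2-bis(TBSO)benzene F6, which is used fresh.
- Phenol 10 is then alkylated with F6 (anhydrous K2CO3, acetone, rt → 50 °C) to give 14.

Step 4. Ruthenium hydride species may move the allyl double bond into conjugation with the ring, and turnover with the electron-poor 1,1-disubstituted partner may be sluggish. The fallback builds the enal by oxidative cleavage and olefination; it sets out from 6 and returns at 8.
- Lemieux–Johnson cleavage of 6 (OsO4 cat., NaIO4, 2,6-lutidine, dioxane/H2O) should give 2-[3-acetyl-6-(TBSO)-2-hydroxyphenyl]acetaldehyde F7, which may rest as its cyclic lactol through the ortho hydroxyl.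
- Wittig olefination of F7 with the stabilised ylide 2-(triphenylphosphoranylidene)propanal (toluene, 80 °C) should give the (E)-enal 8.

Further compounds
F1 | step 11 | (E)-1-{4-(tert-butyldimethylsilyloxy)-3-[(E)-4-(tert-butyldimethylsilyloxy)-3-methylbut-2-enyl]-2-hydroxyphenyl}-3-(dimethylamino)prop-2-en-1-one | CN(C)/C=C/C(=O)c1ccc(O[Si](C)(C)C(C)(C)C)c(C/C=C(\C)CO[Si](C)(C)C(C)(C)C)c1O
F2 | step 11 | 7-(tert-butyldimethylsilyloxy)-8-[(E)-4-(tert-butyldimethylsilyloxy)-3-methylbut-2-enyl]-4H-chromen-4-one | O=c1ccoc2c1ccc(O[Si](C)(C)C(C)(C)C)c2C/C=C(\C)CO[Si](C)(C)C(C)(C)C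
F3 | step 11 | 4-bromo-1,2-bis(tert-butyldimethylsilyloxy)benzene | Brc1ccc(O[Si](C)(C)C(C)(C)C)c(O[Si](C)(C)C(C)(C)C)c1
F4 | step 11 | [3,4-bis(tert-butyldimethylsilyloxy)phenyl]lithium | [Li]c1ccc(O[Si](C)(C)C(C)(C)C)c(O[Si](C)(C)C(C)(C)C)c1
F5 | step 11 | [3,4-bis(tert-butyldimethylsilyloxy)phenyl]boronic acid | OB(O)c1ccc(O[Si](C)(C)C(C)(C)C)c(O[Si](C)(C)C(C)(C)C)c1
F6 | step 9 | 4-(bromomethyl)-1,2-bis(tert-butyldimethylsilyloxy)benzene | BrCc1ccc(O[Si](C)(C)C(C)(C)C)c(O[Si](C)(C)C(C)(C)C)c1
F7 | step 4 | 2-[3-acetyl-6-(tert-butyldimethylsilyloxy)-2-hydroxyphenyl]acetaldehyde | CC(=O)c1ccc(O[Si](C)(C)C(C)(C)C)c(CC=O)c1O
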